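What a flask still holds of Q is the reading we lean on: the winter run had 25% left at 15.0 min, the dusk run 30% at 5.00 min.

all flasks: Q 11 mM; E 11.5 mM; X 0.11 mM

| charge | Z | temperature | remark | time |
|---|---|---|---|---|
| winter | 1.7 mM | 65 °C | run made earlier |  |
| dusk | 2.4 mM | 80 °C | run made earlier |  |
| red | 1.1 mM | 90 °C |  | 5.0 min |
| amber | 1.1 mM | 70 °C |  | 5.0 min |
| blue | 3.0 mM | 70 °C |  | 5.0 min |
| teal | 3.0 mM | 90 °C |  | 5.0 min |

- winter (time / min: D / %, L / %, Q / %): 3.00: 24, 0, 70; 6.00: 45, 7, 56; 10.0: 50, 12, 38; 15.0: 53, 21, 25
- dusk (time / min: D / %, L / %, Q / %): 1.50: 33, 1, 62; 3.00: 53, 9, 44; 5.00: 59, 17, 30; 6.00: 56, 17, 29; 8.00: 52, 21, 18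

(readings scatter by 2 percentage points)

- the numbers in the tables scatter by 2 percentage points (one standard deviation)

1. the flasks put in order of amount of D, in percent of the Q charged, best first, at 5.0 min (red / amber / blue / teal)
2. the amount of D, in percent of the Q charged of the flask you put first, at 5.0 min
3. the amount of D, in percent of the Q charged of the flask you put last, at 5.0 min

We must choose which flask to run next for D. If Q falls first-order at constant [Z] (pseudo-first-order), then at a given temperature the Q left depends on the product [Z]·t, and integrating the rate gives Q left = exp(−ln(2)·[Z]t/H). The winter run gives H = 12.7 mM·min and the dusk run 6.91 mM·min. These runs differ in both [Z] and temperature, so the proportionality to [Z] is assumed, not shown. Interpolating the logarithm in temperature gives 10.4 mM·min at 70 °C: this halving dose, the [Z]·t that takes Q to half its amount, is what we carry.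

By our reckoning amber keeps 69.3% of its Q and blue, at its own 70 °C, 36.8%. The dose of blue is smaller than that of the winter run, so blue stays within the doses read. Borrowing as a rough allowance the 7% of L read in the winter run at 6.00 min, we estimate about 56.2% of D in blue. For teal we reckon nothing: its temperature lies above both runs, and in the dusk run the halving dose read at 1.50 min was 5.22 mM·min, smaller than the later value. We would run blue.

The forecast says teal > blue > red > amber, with 56% in teal and 34% in amber, and adds: “Teal versus blue is close, and the Z order is assumed, not established.”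

The flasks come out blue > teal > red > amber, with 57.8% of D in blue and 32.3% in amber, under this scheme:

    Q + Z ⇌ Z + D (K = 2.10, k = 3.70 L mol⁻¹ s⁻¹, Ea = 48.0 kJ mol⁻¹, ΔH = −45.0 kJ mol⁻¹)
    E + X + D → X + L (k = 9800 L² mol⁻² s⁻¹, Ea = 22.0 kJ mol⁻¹)
    2 X ⇌ G, settled at all times (K = 2.40 × 10⁵ L mol⁻¹, ΔH = −25.0 kJ mol⁻¹)
    (constants at 90 °C)

At 5.0 min amber holds 63.2% of its Q against our 69.3%, and blue 33.2% against our 36.8%, while teal holds 52.2% of D. A neighbour of amber is charged with 2.8 mM of Z, a dose of 14.0 mM·min, so by the halving dose we reckon 39.3% of Q left in it. That flask holds 35.1% of Q, with 8.73% of L and 56.1% of D.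

(All runs stem from a simulated flask on assumed constants.)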